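At early times target climbs in both earlier runs. The highest reading stands at 0.667 h, and after that it falls away.

| setting | alder | maple | flask |
|---|---|---|---|
| substrate | 0.13 M | 0.30 M | 0.20 M |
| partner | 0.26 M | 0.26 M | 0.260 M |
| remark | run made earlier | run made earlier |  |
| time |  |  | 30 h |

| run | time / h | target / % |
|---|---|---|
| alder | 0.250 | 27.2 |
| alder | 0.667 | 32.6 |
| alder | 1.50 | 23.5 |
| alder | 4.00 | 8.2 |
| alder | 10.0 | 0 |
| alder | 25.0 | 1.1 |
| maple | 0.250 | 19.9 |
| maple | 0.667 | 20.7 |
| maple | 1.50 | 12.9 |
| maple | 4.00 | 4.9 |
| maple | 10.0 | 1.2 |
| maple | 25.0 | 0.2 |

(scatter of a reading: 1 percentage point)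

- percentages count the substrate that a species holds: one side product counts as two
- on the list of suspects stand: 2 partner -> homo product; partner + intermediate -> target; substrate + intermediate -> side product; substrate -> intermediate; target -> over-reaction product

1. the best time, 30 h at the latest, for target
2. the amount of target, in percent of the substrate charged, at that time

I start from the end state. On the list, target goes on to over-reaction product, so I expect target to vanish and what was made to end as that product. For the speed, I take the alder run between 1.50 h and 4.00 h: the readings fall from 23.5% to 8.2%, and a first-order decay then gives 2.37 h. This is the tail time constant τ, the time in which target shrinks by a factor e once its making has stopped. It is a reading and carries the scatter. It is short against 30 h, so I look for the best time early. Interpolating the readings at 0.667 h to 0.20 M of substrate, I commit to 27.7% near that time.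

The forecast, “Scaling the observed peaks”, gives 26% (23% to 29%) at 0.55 h (0.35 h to 0.8 h).

The flask gives 26.9% at 0.451 h, lower and earlier than my reckoning.

    2 partner → homo product (k = 0.846 L mol⁻¹ min⁻¹)
    partner + intermediate → target (k = 1.51 L mol⁻¹ min⁻¹)
    substrate + intermediate → side product (k = 0.149 L mol⁻¹ min⁻¹)
    substrate → intermediate (k = 0.0791 min⁻¹)
    target → over-reaction product (k = 0.00742 min⁻¹)

At 30.0 h the flask holds 0% target and 32.2% over-reaction product. Grown back over the best time, the peak gains the factor exp(t/τ) = 1.21, which gives 32.6%, close to that end value.

A second flask has [partner] = 1.0 M and a best of 32.4%. Assuming the same best time there, the factor gives 39.1% over-reaction product. That flask ends with 39.1%.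

(The earlier runs and the new flask were generated by integration with constants of no real substance; the scatter is artificial.)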